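**Retrosynthetic overview**

1. The target is a (3Z,4S)-3-arylidene-4-benzyl-γ-butyrolactone (ring atoms O1, C2(=O), C3, C4, C5; labels kept for open-chain precursors). The strategy rests on the exocyclic C3=CH alkene, which holds carbonyl carbon C2 and the 3,4-dihydroxy-5-methoxyphenyl ring (ring B) cis to each other.
2. The O1–C2 lactone bond is opened to a γ-hydroxy acrylic acid. Its alkene is assembled in one operation from C-silyl alkyne 13, CO2 and arylzinc 19 on nickel, forming the C2–C3 bond and the aryl–benzylidene-carbon bond; silicon steers the regiochemistry and is then exchanged for H.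
3. C4 is set by lipase desymmetrisation of the prochiral 2-benzylpropane-1,3-diol made from vanillin and diethyl malonate; the alkyne comes from a Corey–Fuchs homologation with C-silylation.
4. Arylzinc 19 comes from 5-bromo-2-hydroxy-3-methoxybenzaldehyde by Dakin oxidation, bis-MOM protection and Br/Li/Zn exchange.
5. Both benzene rings are bought; the only ring formed is the γ-lactone, closed in step 15 after the key step.

Key step: step 14

Assumption: acetylation of diol 6 with Burkholderia cepacia lipase and vinyl acetate is taken to give the (R)-monoacetate 7, the usual sense for 2-benzylpropane-1,3-diols. If the sense is opposite, hydrolysis of the diacetate with the same enzyme gives (R)-7.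

**Route**

Step 1
Reactants: 1 vanillin
Product: 2 3-methoxy-4-(methoxymethoxy)benzaldehyde
Conditions: MOMCl, i-Pr2NEt, CH2Cl2, 0 °C to rt
Reagents that add atoms: chloromethyl methyl ether, COCCl
Why: O-alkylation of the phenol by the reactive α-chloro ether (MOM protection) should be clean and leaves the aldehyde untouched.

Step 2
Reactants: 2 3-methoxy-4-(methoxymethoxy)benzaldehyde; 3 diethyl malonate
Product: 4 diethyl 2-[3-methoxy-4-(methoxymethoxy)benzylidene]malonate
Conditions: piperidine (cat.), AcOH (cat.), toluene, reflux, Dean–Stark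
Reagents that add atoms: none
Why: Knoevenagel condensation of an aromatic aldehyde with a malonate is driven to completion by azeotropic removal of water.

Step 3
Reactants: 4 diethyl 2-[3-methoxy-4-(methoxymethoxy)benzylidene]malonate
Product: 5 diethyl 2-[3-methoxy-4-(methoxymethoxy)benzyl]malonate
Conditions: H2 (1 atm), 10% Pd/C, EtOAc, rt
Reagents that add atoms: none
Why: Heterogeneous hydrogenation saturates the electron-poor alkene, and the aryl MOM ether and the esters are inert because no benzylic C–O bond is present.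

Step 4
Reactants: 5 diethyl 2-[3-methoxy-4-(methoxymethoxy)benzyl]malonate
Product: 6 2-[3-methoxy-4-(methoxymethoxy)benzyl]propane-1,3-diol
Conditions: LiAlH4, THF, 0 °C to rt; H2O/aq NaOH work-up
Reagents that add atoms: none
Why: Hydride reduction of both esters should give the prochiral 1,3-diol, with the MOM ether stable to LiAlH4.

Step 5
Reactants: 6 2-[3-methoxy-4-(methoxymethoxy)benzyl]propane-1,3-diol
Product: 7 (R)-3-hydroxy-2-[3-methoxy-4-(methoxymethoxy)benzyl]propyl acetate
Conditions: immobilised Burkholderia cepacia lipase (Amano PS), vinyl acetate, t-BuOMe, rt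
Reagents that add atoms: vinyl acetate, C=COC(C)=O
Why: Lipase-catalysed irreversible transesterification acylates one of the two enantiotopic hydroxymethyl arms, and this enzymatic group selection sets the future C4 stereocentre.

Step 6
Reactants: 7 (R)-3-hydroxy-2-[3-methoxy-4-(methoxymethoxy)benzyl]propyl acetate
Product: 8 (S)-3-[(tert-butyldimethylsilyl)oxy]-2-[3-methoxy-4-(methoxymethoxy)benzyl]propyl acetate
Conditions: TBSCl, imidazole, DMF, 0 °C
Reagents that add atoms: tert-butyldimethylsilyl chloride, CC(C)(C)[Si](C)(C)Cl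
Why: Imidazole-promoted silylation of the primary alcohol, run directly on the fresh monoacetate, forestalls 1,3-acyl migration that would erode the enantiomeric purity.

Step 7
Reactants: 8 (S)-3-[(tert-butyldimethylsilyl)oxy]-2-[3-methoxy-4-(methoxymethoxy)benzyl]propyl acetate
Product: 9 (S)-3-[(tert-butyldimethylsilyl)oxy]-2-[3-methoxy-4-(methoxymethoxy)benzyl]propan-1-ol
Conditions: K2CO3 (cat.), MeOH, 0 °C
Reagents that add atoms: none
Why: Base-catalysed transesterification to methanol removes the acetate, and at 0 °C neither the TBS ether nor an O-to-O silyl shift (which would racemise) should interfere.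

Step 8
Reactants: 9 (S)-3-[(tert-butyldimethylsilyl)oxy]-2-[3-methoxy-4-(methoxymethoxy)benzyl]propan-1-ol
Product: 10 (R)-3-[(tert-butyldimethylsilyl)oxy]-2-[3-methoxy-4-(methoxymethoxy)benzyl]propanal
Conditions: TEMPO (cat.), PhI(OAc)2, CH2Cl2, rt
Reagents that add atoms: none
Why: The oxoammonium (TEMPO) oxidation stops at the aldehyde and is base-free, so the α-stereocentre should not epimerise (the descriptor changes only through CIP priorities).

Step 9
Reactants: 10 (R)-3-[(tert-butyldimethylsilyl)oxy]-2-[3-methoxy-4-(methoxymethoxy)benzyl]propanal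
Product: 11 (S)-tert-butyl({4,4-dibromo-2-[3-methoxy-4-(methoxymethoxy)benzyl]but-3-en-1-yl}oxy)dimethylsilane
Conditions: CBr4, PPh3, 2,6-lutidine, CH2Cl2, 0 °C
Reagents that add atoms: carbon tetrabromide, BrC(Br)(Br)Br
Why: Ramirez dibromo-olefination (first half of the Corey–Fuchs sequence) is a Wittig-type reaction under buffered, nearly neutral conditions that spare the silyl ether, the MOM ether and the α-stereocentre.

Step 10
Reactants: 11 (S)-tert-butyl({4,4-dibromo-2-[3-methoxy-4-(methoxymethoxy)benzyl]but-3-en-1-yl}oxy)dimethylsilane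
Product: 13 (S)-tert-butyl({2-[3-methoxy-4-(methoxymethoxy)benzyl]-4-(trimethylsilyl)but-3-yn-1-yl}oxy)dimethylsilane, via lithium acetylide 12 (not isolated)
Conditions: n-BuLi (2.2 equiv), THF, −78 °C; then TMSCl, −78 °C to rt
Reagents that add atoms: chlorotrimethylsilane, C[Si](C)(C)Cl
Why: The second half of the Corey–Fuchs reaction (Br/Li exchange, Fritsch–Buttenberg–Wiechell rearrangement, deprotonation) gives the lithium acetylide, which is C-silylated in the same flask.

Step 11
Reactants: 14 5-bromo-2-hydroxy-3-methoxybenzaldehyde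
Product: 16 5-bromo-3-methoxybenzene-1,2-diol, via aryl formate 15 (not isolated)
Conditions: 30% aq H2O2, NaOH, H2O/THF, 0 °C to rt, argon; then aq HCl
Reagents that add atoms: hydrogen peroxide, OO
Why: Dakin oxidation of an ortho-hydroxybenzaldehyde (hydroperoxide addition, aryl migration to oxygen, hydrolysis of the formate) places the second hydroxyl exactly where the formyl group was.

Step 12
Reactants: 16 5-bromo-3-methoxybenzene-1,2-diol
Product: 17 5-bromo-1-methoxy-2,3-bis(methoxymethoxy)benzene
Conditions: MOMCl (3 equiv), i-Pr2NEt, CH2Cl2, 0 °C to rt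
Reagents that add atoms: chloromethyl methyl ether, COCCl
Why: Double O-alkylation of the catechol gives base-stable acetals that tolerate the organolithium and organozinc stages.

Step 13
Reactants: 17 5-bromo-1-methoxy-2,3-bis(methoxymethoxy)benzene
Product: 19 [3-methoxy-4,5-bis(methoxymethoxy)phenyl]zinc chloride (THF solution used directly), via aryllithium 18 (not isolated)
Conditions: t-BuLi (2 equiv), THF, −78 °C; then ZnCl2 (THF), −78 to 0 °C
Reagents that add atoms: zinc chloride, Cl[Zn]Cl
Why: Bromine–lithium exchange at −78 °C outruns MOM-directed ortho-lithiation, the second equivalent of t-BuLi destroys the tert-butyl bromide, and transmetallation to zinc gives the mild aryl donor.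

Step 14
Reactants: 13 (S)-tert-butyl({2-[3-methoxy-4-(methoxymethoxy)benzyl]-4-(trimethylsilyl)but-3-yn-1-yl}oxy)dimethylsilane; 20 carbon dioxide; 19 [3-methoxy-4,5-bis(methoxymethoxy)phenyl]zinc chloride
Product: 22 (E)-2-{(S)-1-[(tert-butyldimethylsilyl)oxy]-3-[3-methoxy-4-(methoxymethoxy)phenyl]propan-2-yl}-3-[3-methoxy-4,5-bis(methoxymethoxy)phenyl]-3-(trimethylsilyl)acrylic acid, via oxanickelacycle 21 (not isolated)
Conditions: Ni(cod)2 (1.0 equiv), DBU (3 equiv), CO2 (1 atm), THF, 0 °C; argon purge, then 19 (3 equiv), 0 °C to rt; cold 1 M aq HCl work-up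
Reagents that add atoms: none
Why: Zerovalent nickel ligated by DBU joins the alkyne and CO2 by oxidative cyclisation to the five-membered oxanickelacycle 21, forming the C2–C3 bond at the alkyne carbon remote from silicon with divalent nickel on the silyl-bearing carbon; transmetallation from 19 and C–C reductive elimination then put ring B where nickel was. The closest known reaction type is the nickel-mediated alkylative and arylative carboxylation of alkynes, trimethylsilylalkynes included, with CO2 and organozinc reagents. No ring of the target closes here: the only ring is the transient metallacycle, formed by oxidative cyclisation and opened again by reductive elimination, and the lactone is left for step 15. No stereocentre is created, and C4 is carried through because neither DBU nor the arylzinc should remove the propargylic hydrogen; the new stereo-element is the alkene geometry, fixed by the cis Ni–C and C–CO2 bonds of the metallacycle and by reductive elimination with retention. The step needs regioselectivity (carboxyl on C3 and not on the silyl-bearing carbon), which the trimethylsilyl group secures by its preference to sit next to nickel, and syn selectivity (ring B cis to CO2H), which the metallacycle secures; the TBS ether keeps the hydroxyl from forming a carbonate or quenching the arylzinc.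

Step 15
Reactants: 22 (E)-2-{(S)-1-[(tert-butyldimethylsilyl)oxy]-3-[3-methoxy-4-(methoxymethoxy)phenyl]propan-2-yl}-3-[3-methoxy-4,5-bis(methoxymethoxy)phenyl]-3-(trimethylsilyl)acrylic acid
Product: 24 (3Z,4S)-3-[3-methoxy-4,5-bis(methoxymethoxy)benzylidene]-4-[3-methoxy-4-(methoxymethoxy)benzyl]dihydrofuran-2(3H)-one, via hydroxy acid 23 (not isolated)
Conditions: TBAF (6 equiv, 1 M in THF), THF, 0 to 50 °C, dark; then 1 M aq HCl to pH 2, rt
Reagents that add atoms: none
Why: Fluoride cleaves the O–Si bond and the aryl-activated vinylic C–Si bond (protodesilylation in the σ-plane, hence with retention, possibly assisted by silyl transfer to the freed alkoxide that lies cis to silicon), and acidification of the γ-hydroxy acid closes the lactone by 5-exo-trig acyl substitution.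

Step 16
Reactants: 24 (3Z,4S)-3-[3-methoxy-4,5-bis(methoxymethoxy)benzylidene]-4-[3-methoxy-4-(methoxymethoxy)benzyl]dihydrofuran-2(3H)-one
Product: 25 (3Z,4S)-3-(3,4-dihydroxy-5-methoxybenzylidene)-4-(4-hydroxy-3-methoxybenzyl)dihydrofuran-2(3H)-one
Conditions: HCl (3 M in MeOH), THF, 0 °C to rt, dark
Reagents that add atoms: none
Why: Acid-catalysed acetal exchange with methanol removes the three aryl MOM groups under conditions in which the γ-lactone persists, and low temperature and exclusion of light are meant to preserve the Z-alkene.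

**Compound list**

1 | vanillin (4-hydroxy-3-methoxybenzaldehyde) | COc1cc(C=O)ccc1O | starting material
2 | 3-methoxy-4-(methoxymethoxy)benzaldehyde | COc1cc(C=O)ccc1OCOC | intermediate
3 | diethyl malonate | CCOC(=O)CC(=O)OCC | starting material
4 | diethyl 2-[3-methoxy-4-(methoxymethoxy)benzylidene]malonate | COc1cc(C=C(C(=O)OCC)C(=O)OCC)ccc1OCOC | intermediate
5 | diethyl 2-[3-methoxy-4-(methoxymethoxy)benzyl]malonate | COc1cc(CC(C(=O)OCC)C(=O)OCC)ccc1OCOC | intermediate
6 | 2-[3-methoxy-4-(methoxymethoxy)benzyl]propane-1,3-diol | COc1cc(CC(CO)CO)ccc1OCOC | intermediate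
7 | (R)-3-hydroxy-2-[3-methoxy-4-(methoxymethoxy)benzyl]propyl acetate | COc1cc(C[C@@H](COC(C)=O)CO)ccc1OCOC | intermediate
8 | (S)-3-[(tert-butyldimethylsilyl)oxy]-2-[3-methoxy-4-(methoxymethoxy)benzyl]propyl acetate | COc1cc(C[C@@H](COC(C)=O)CO[Si](C)(C)C(C)(C)C)ccc1OCOC | intermediate
9 | (S)-3-[(tert-butyldimethylsilyl)oxy]-2-[3-methoxy-4-(methoxymethoxy)benzyl]propan-1-ol | COc1cc(C[C@@H](CO)CO[Si](C)(C)C(C)(C)C)ccc1OCOC | intermediate
10 | (R)-3-[(tert-butyldimethylsilyl)oxy]-2-[3-methoxy-4-(methoxymethoxy)benzyl]propanal | COc1cc(C[C@@H](C=O)CO[Si](C)(C)C(C)(C)C)ccc1OCOC | intermediate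
11 | (S)-tert-butyl({4,4-dibromo-2-[3-methoxy-4-(methoxymethoxy)benzyl]but-3-en-1-yl}oxy)dimethylsilane | COc1cc(C[C@@H](C=C(Br)Br)CO[Si](C)(C)C(C)(C)C)ccc1OCOC | intermediate
12 | lithium acetylide of 13 (C–Li in place of C–SiMe3), not isolated | COc1cc(C[C@@H](C#C[Li])CO[Si](C)(C)C(C)(C)C)ccc1OCOC | intermediate
13 | (S)-tert-butyl({2-[3-methoxy-4-(methoxymethoxy)benzyl]-4-(trimethylsilyl)but-3-yn-1-yl}oxy)dimethylsilane | COc1cc(C[C@@H](C#C[Si](C)(C)C)CO[Si](C)(C)C(C)(C)C)ccc1OCOC | intermediate
14 | 5-bromo-2-hydroxy-3-methoxybenzaldehyde | COc1cc(Br)cc(C=O)c1O | starting material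
15 | 5-bromo-2-hydroxy-3-methoxyphenyl formate, not isolated | COc1cc(Br)cc(OC=O)c1O | intermediate
16 | 5-bromo-3-methoxybenzene-1,2-diol | COc1cc(Br)cc(O)c1O | intermediate
17 | 5-bromo-1-methoxy-2,3-bis(methoxymethoxy)benzene | COc1cc(Br)cc(OCOC)c1OCOC | intermediate
18 | [3-methoxy-4,5-bis(methoxymethoxy)phenyl]lithium, not isolated | COc1cc([Li])cc(OCOC)c1OCOC | intermediate
19 | [3-methoxy-4,5-bis(methoxymethoxy)phenyl]zinc chloride | COc1cc([Zn]Cl)cc(OCOC)c1OCOC | intermediate
20 | carbon dioxide | O=C=O | starting material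
21 | oxanickelacycle (1-oxa-2-nickelacyclopent-3-en-5-one; Ni on the silyl-bearing carbon, DBU ligands omitted), not isolated | COc1cc(C[C@@H](C2=C([Si](C)(C)C)[Ni]OC2=O)CO[Si](C)(C)C(C)(C)C)ccc1OCOC | intermediate
22 | (E)-2-{(S)-1-[(tert-butyldimethylsilyl)oxy]-3-[3-methoxy-4-(methoxymethoxy)phenyl]propan-2-yl}-3-[3-methoxy-4,5-bis(methoxymethoxy)phenyl]-3-(trimethylsilyl)acrylic acid | COc1cc(C[C@@H](/C(C(=O)O)=C(/c2cc(OCOC)c(OCOC)c(OC)c2)[Si](C)(C)C)CO[Si](C)(C)C(C)(C)C)ccc1OCOC | intermediate
23 | (Z)-2-{(S)-1-hydroxy-3-[3-methoxy-4-(methoxymethoxy)phenyl]propan-2-yl}-3-[3-methoxy-4,5-bis(methoxymethoxy)phenyl]acrylic acid, not isolated | COc1cc(C[C@@H](/C(C(=O)O)=C/c2cc(OCOC)c(OCOC)c(OC)c2)CO)ccc1OCOC | intermediate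
24 | (3Z,4S)-3-[3-methoxy-4,5-bis(methoxymethoxy)benzylidene]-4-[3-methoxy-4-(methoxymethoxy)benzyl]dihydrofuran-2(3H)-one | COc1cc(C[C@@H]2COC(=O)/C2=C\c2cc(OCOC)c(OCOC)c(OC)c2)ccc1OCOC | intermediate
25 | (3Z,4S)-3-(3,4-dihydroxy-5-methoxybenzylidene)-4-(4-hydroxy-3-methoxybenzyl)dihydrofuran-2(3H)-one | COc1cc(C[C@@H]2COC(=O)/C2=C\c2cc(O)c(O)c(OC)c2)ccc1O | target

**Step count**

Total: 16 steps. Longest linear sequence: 13 steps (steps 1–10, then 14–16); the arylzinc branch is steps 11–13.

**Steps most likely to fail**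

Step 14. Oxidative cyclisation may be sluggish at the branched, silylated alkyne, or transmetallation from zinc may be slow, so that the Ni–C bond is protonated on work-up and hydrocarboxylation replaces arylation. The fallback sets out from 13 and returns at 22. Compound 13 is complexed with Ti(O-i-Pr)4 and i-PrMgCl (2 equiv) in Et2O at −78 to −50 °C. The titanium–alkyne complex should take up CO2 at the carbon remote from silicon, and iodinolysis (I2) of the remaining C–Ti bond would give (Z)-2-{(S)-1-[(tert-butyldimethylsilyl)oxy]-3-[3-methoxy-4-(methoxymethoxy)phenyl]propan-2-yl}-3-iodo-3-(trimethylsilyl)acrylic acid F1. Negishi coupling of F1 with 19 (Pd(PPh3)4, THF, 50 °C, one extra equivalent of 19 for the acid) replaces iodine by ring B with retention and gives 22.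

Step 15. Protodesilylation may stall, may lose the alkene geometry through inversion of a transient α-aryl vinyl anion, or the base may move the double bond into the ring. The fallback builds the alkene without silicon; it sets out from 13 and returns at 24.
- K2CO3 in MeOH removes the alkynyl silyl group to give (S)-tert-butyl({2-[3-methoxy-4-(methoxymethoxy)benzyl]but-3-yn-1-yl}oxy)dimethylsilane F2.
- Sonogashira coupling with 17 (Pd(PPh3)4, CuI, Et3N, DMF, 70 °C) gives (S)-tert-butyl({2-[3-methoxy-4-(methoxymethoxy)benzyl]-4-[3-methoxy-4,5-bis(methoxymethoxy)phenyl]but-3-yn-1-yl}oxy)dimethylsilane F3.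
- TBAF frees (S)-2-[3-methoxy-4-(methoxymethoxy)benzyl]-4-[3-methoxy-4,5-bis(methoxymethoxy)phenyl]but-3-yn-1-ol F4.
- Hydroxyl-directed trans-hydrostannation (Bu3SnH, [Cp*RuCl]4 cat., CH2Cl2, rt) should place tin on C3 and hydrogen trans to it on the benzylidene carbon, giving (R,Z)-2-[3-methoxy-4-(methoxymethoxy)benzyl]-4-[3-methoxy-4,5-bis(methoxymethoxy)phenyl]-3-(tributylstannyl)but-3-en-1-ol F5.
- Iodine (CH2Cl2, 0 °C) exchanges tin with retention to give (R,Z)-3-iodo-2-[3-methoxy-4-(methoxymethoxy)benzyl]-4-[3-methoxy-4,5-bis(methoxymethoxy)phenyl]but-3-en-1-ol F6.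
- Palladium-catalysed carbonylative lactonisation (PdCl2(PPh3)2, CO 1 atm, Et3N, THF, 60 °C) inserts C2 cis to ring B and closes the ring to 24.

Step 16. Acid or stray light may isomerise the push–pull Z-arylidene to the E-isomer during MOM cleavage, or methanol may open the lactone. The fallback changes the order of unmasking so that acid acts while the alkene is still tetrasubstituted and twisted out of conjugation; it sets out from 22 and returns at 25. Treatment of 22 with HCl in MeOH removes the three MOM groups and the TBS ether and lactonises, giving (3E,4S)-3-[(3,4-dihydroxy-5-methoxyphenyl)(trimethylsilyl)methylene]-4-(4-hydroxy-3-methoxybenzyl)dihydrofuran-2(3H)-one F7. Fluoride protodesilylation of F7 (TBAF, THF, argon, dark, then immediate mild acidification) as the last, non-acidic step would give 25.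

Further compounds
F1 | step 14 | (Z)-2-{(S)-1-[(tert-butyldimethylsilyl)oxy]-3-[3-methoxy-4-(methoxymethoxy)phenyl]propan-2-yl}-3-iodo-3-(trimethylsilyl)acrylic acid | COc1cc(C[C@@H](/C(C(=O)O)=C(/I)[Si](C)(C)C)CO[Si](C)(C)C(C)(C)C)ccc1OCOC
F2 | step 15 | (S)-tert-butyl({2-[3-methoxy-4-(methoxymethoxy)benzyl]but-3-yn-1-yl}oxy)dimethylsilane | COc1cc(C[C@@H](C#C)CO[Si](C)(C)C(C)(C)C)ccc1OCOC
F3 | step 15 | (S)-tert-butyl({2-[3-methoxy-4-(methoxymethoxy)benzyl]-4-[3-methoxy-4,5-bis(methoxymethoxy)phenyl]but-3-yn-1-yl}oxy)dimethylsilane | COc1cc(C[C@@H](C#Cc2cc(OCOC)c(OCOC)c(OC)c2)CO[Si](C)(C)C(C)(C)C)ccc1OCOC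
F4 | step 15 | (S)-2-[3-methoxy-4-(methoxymethoxy)benzyl]-4-[3-methoxy-4,5-bis(methoxymethoxy)phenyl]but-3-yn-1-ol | COc1cc(C[C@@H](C#Cc2cc(OCOC)c(OCOC)c(OC)c2)CO)ccc1OCOC
F5 | step 15 | (R,Z)-2-[3-methoxy-4-(methoxymethoxy)benzyl]-4-[3-methoxy-4,5-bis(methoxymethoxy)phenyl]-3-(tributylstannyl)but-3-en-1-ol | COc1cc(C[C@@H](/C([Sn](CCCC)(CCCC)CCCC)=C/c2cc(OCOC)c(OCOC)c(OC)c2)CO)ccc1OCOC
F6 | step 15 | (R,Z)-3-iodo-2-[3-methoxy-4-(methoxymethoxy)benzyl]-4-[3-methoxy-4,5-bis(methoxymethoxy)phenyl]but-3-en-1-ol | COc1cc(C[C@@H](/C(I)=C/c2cc(OCOC)c(OCOC)c(OC)c2)CO)ccc1OCOC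
F7 | step 16 | (3E,4S)-3-[(3,4-dihydroxy-5-methoxyphenyl)(trimethylsilyl)methylene]-4-(4-hydroxy-3-methoxybenzyl)dihydrofuran-2(3H)-one | COc1cc(C[C@@H]2COC(=O)/C2=C(\c2cc(O)c(O)c(OC)c2)[Si](C)(C)C)ccc1O
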